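**Retrosynthetic overview**
1. Target ⇐ deprotection and hydrogenation ⇐ Claisen rearrangement of a diosphenol (oct-2-en-4-yl) enol ether (C3–C1′ bond, C1′ by chirality transfer) ⇐ ring A closed by a sulfone Dieckmann reaction (C1–C2), then oxidative desulfonylation.
2. Ring B ⇐ amine-catalysed formal [3+3] annulation (SN2′-type Michael addition, then intramolecular Michael addition) of the acyclic methyl ketone 8 with the nitroallylic acetate 12, which makes C6–C7 and C4a–C8a in one operation; ring B is formed first, ring A second.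
3. Enabling feature: ring B is a 1,4-dioxygenated cyclohexane (C5–OH, C8–OH), i.e. two three-carbon units C4a–C5(O)–C6 and C7–C8(O)–C8a joined at C6–C7 and C4a–C8a, each with its oxygen on the central carbon. With C5 as a ketone, C4a and C6 are nucleophilic; with C8 as a nitro group (masked ketone), C7 and C8a are electrophilic.
4. Stereocontrol: C4 by decarboxylative allylation before the key step, C7 by the annulation catalyst, C4a and C8a by equilibration, C5 and C8 by hydride reductions.

Key step: step 8

Remark: target numbering is used for all intermediates (C1 ring ketone, C2 enol carbon, C3, C4 quaternary carbon, C4a, C5 to C8, C8a, C1′ side-chain stereocentre; β is the face of H-4a). Descriptors appear in names only where assigned; the SMILES are decisive. The target is taken to rest as the drawn 2-hydroxy-2-en-1-one tautomer and open hydroxy ketone.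

**Route**

Step 1
Reactants: 1 allyl propanoate; 2 3-(benzyloxy)propanal
Product: 3 allyl 5-(benzyloxy)-3-hydroxy-2-methylpentanoate (diastereomer mixture)
Conditions: LiN(i-Pr)2, THF, −78 °C; then H2O
Reagents that add atoms: none
Why: Aldol addition of the lithium ester enolate to the aldehyde is reliable, and both new stereocentres are removed later, so no control is needed.

Step 2
Reactants: 3 allyl 5-(benzyloxy)-3-hydroxy-2-methylpentanoate
Product: 4 allyl 5-(benzyloxy)-2-methyl-3-oxopentanoate (racemic)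
Conditions: Dess–Martin periodinane, CH2Cl2, 0 °C to rt
Reagents that add atoms: none
Why: Dess–Martin oxidation of a β-hydroxy ester to the β-keto ester runs under near-neutral conditions that spare the β-benzyloxy ketone.

Step 3
Reactants: 4 allyl 5-(benzyloxy)-2-methyl-3-oxopentanoate; 5 phenyl vinyl sulfone
Product: 6 allyl 2-[3-(benzyloxy)propanoyl]-2-methyl-4-(phenylsulfonyl)butanoate (racemic)
Conditions: DBU (10 mol %), MeCN, rt
Reagents that add atoms: none
Why: Michael addition of the α-methyl β-keto ester to the vinyl sulfone builds the quaternary carbon (future C4) as a racemate, whose configuration is fixed only in step 4.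

Step 4
Reactants: 6 allyl 2-[3-(benzyloxy)propanoyl]-2-methyl-4-(phenylsulfonyl)butanoate
Product: 7 (4R)-1-(benzyloxy)-4-methyl-4-[2-(phenylsulfonyl)ethyl]hept-6-en-3-one
Conditions: Pd2(dba)3 (2.5 mol %), (S)-t-Bu-PHOX or its enantiomer (6 mol %; the one that gives (R)-7), toluene, 30 °C
Reagents that add atoms: none
Why: Decarboxylative asymmetric allylic alkylation: zerovalent palladium ionises the allyl ester, CO2 is lost, and the ligand-bound allylpalladium enolate is allylated on one enantioface, which sets C4.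

Step 5
Reactants: 7 (4R)-1-(benzyloxy)-4-methyl-4-[2-(phenylsulfonyl)ethyl]hept-6-en-3-one
Product: 8 (4R)-7-(benzyloxy)-4-methyl-4-[2-(phenylsulfonyl)ethyl]heptane-2,5-dione
Conditions: PdCl2 (10 mol %), CuCl, O2 (1 atm), DMF/H2O 7:1, rt
Reagents that add atoms: water, O
Why: Wacker oxidation with Markovnikov selectivity turns the allyl group into the acetonyl unit C4a–C5(=O)–C6 without touching C4.

Step 6
Reactants: 9 (E)-1-nitroprop-1-ene; 10 ethyl glyoxylate
Product: 11 ethyl (E)-2-hydroxy-3-nitropent-3-enoate (racemic)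
Conditions: imidazole (1 equiv), THF, rt
Reagents that add atoms: none
Why: Morita–Baylis–Hillman reaction of a nitroalkene with an activated aldehyde joins C8 to C8a; the carbinol stereocentre is lost in step 8.

Step 7
Reactants: 11 ethyl (E)-2-hydroxy-3-nitropent-3-enoate
Product: 12 ethyl (E)-2-acetoxy-3-nitropent-3-enoate (racemic)
Conditions: Ac2O, pyridine, CH2Cl2, 0 °C
Reagents that add atoms: acetic anhydride, CC(=O)OC(C)=O
Why: Acetylation installs the allylic leaving group that turns the nitroalkene into a 1,3-bis-electrophile.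

Step 8
Reactants: 8 (4R)-7-(benzyloxy)-4-methyl-4-[2-(phenylsulfonyl)ethyl]heptane-2,5-dione; 12 ethyl (E)-2-acetoxy-3-nitropent-3-enoate
Product: 14 ring B nitro keto ester (ethyl 3-methyl-2-nitro-5-oxo-6-[6-(benzyloxy)-3-methyl-4-oxo-1-(phenylsulfonyl)hexan-3-yl]cyclohexane-1-carboxylate, all ring substituents equatorial), via nitroacrylate 13 (not isolated)
Conditions: 1-[(1R,2R)-2-aminocyclohexyl]-3-[3,5-bis(trifluoromethyl)phenyl]thiourea or its enantiomer (20 mol %; the one that gives 7S), PhCO2H (20 mol %), toluene, rt; then Et3N (1.2 equiv), rt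
Reagents that add atoms: none
Why: The catalyst forms the terminal enamine of the unhindered acetonyl ketone, whose C6 adds to the methyl-bearing β-carbon C7 of the nitroalkene; the nitronate expels acetate (SN2′ outcome) to give nitroacrylate 13, and the C4a enol or enamine of the same ketone then adds to C8a. The closest known reaction type is the enamine-mediated [3+3] carbocyclisation (α,α′-annulation) of ketones with 2-nitroallylic esters. Ring B closes by a 6-endo-trig intramolecular Michael addition onto the nitroalkene; ring A is not formed here. C7 is set by the catalyst (hydrogen-bonded nitro group, one enamine face shielded) and, being non-enolisable, anchors the ring, while C4a (α to the C5 ketone), C8a (α to the ester) and C8 (α to nitro) equilibrate to the all-equatorial chair, which is the relative configuration of the target at C4a, C7 and C8a; C4 is carried in from 8. The step needs reaction at the acetonyl ketone only, C6 before C4a, and C- rather than O-cyclisation: the side-chain ketone is flanked by the quaternary carbon and forms no enamine, the methyl carbon is the less hindered enamine terminus, and a simple ketone donor (not a 1,3-dicarbonyl) favours carbocyclisation.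

Step 9
Reactants: 14 ring B nitro keto ester
Product: 16 mixed methyl ketal (2-methoxytetrahydrofuran O5–C(OMe)(CH2CH2OBn)–C4–C4a–C5 fused to ring B), via 5β-alcohol 15 (not isolated)
Conditions: NaBH4, MeOH/THF, −40 °C; then MeOH, CSA (cat.), 4 Å MS, rt
Reagents that add atoms: methanol, CO
Why: Axial hydride attack on the C5 cyclohexanone (faster than on the neopentyl side-chain ketone) gives the equatorial 5β-alcohol, which adds to the side-chain carbonyl and is locked as the mixed methyl ketal, masking both groups.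

Step 10
Reactants: 16 mixed methyl ketal
Product: 17 β-keto ester (C8 ketone)
Conditions: NaOEt (1.05 equiv), EtOH, 0 °C; then O3, CH2Cl2/EtOH, −78 °C
Reagents that add atoms: ozone, [O-][O+]=O
Why: Nef reaction by ozonolysis of the secondary nitronate unmasks the C8 ketone under non-acidic conditions, and the now freely epimerisable C8a stays equatorial.

Step 11
Reactants: 17 β-keto ester
Product: 18 β-hydroxy ester (axial 8β-OH)
Conditions: LiBH(s-Bu)3, THF, −78 °C; then H2O
Reagents that add atoms: none
Why: The bulky hydride attacks the C8 ketone along the equatorial trajectory, giving the axial 8β-alcohol cis to the C7 methyl and the C8a ester, as in selectride reductions of 2-substituted cyclohexanones and cyclic β-keto esters.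

Step 12
Reactants: 18 β-hydroxy ester
Product: 19 8β-O-TBS ether
Conditions: TBSOTf, 2,6-lutidine, CH2Cl2, 0 °C
Reagents that add atoms: tert-butyldimethylsilyl triflate, CC(C)(C)[Si](C)(C)OS(=O)(=O)C(F)(F)F
Why: Silylation protects the hindered axial alcohol for the basic and Mitsunobu steps that follow.

Step 13
Reactants: 19 8β-O-TBS ether
Product: 20 tricyclic β-keto sulfone (ring A closed, C2 epimers)
Conditions: LiN(i-Pr)2 (2.2 equiv), THF, −78 to −30 °C; then H2O
Reagents that add atoms: none
Why: Dieckmann-type intramolecular acylation of the α-sulfonyl carbanion (C2) by the C1 ester closes ring A (six-membered) and is driven by deprotonation of the β-keto sulfone; C8a can epimerise to the trans ring fusion.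

Step 14
Reactants: 20 tricyclic β-keto sulfone
Product: 21 diosphenol (2-hydroxy-2-en-1-one, C3–H)
Conditions: KOt-Bu (1.05 equiv), THF, −78 °C; then 2-(phenylsulfonyl)-3-phenyloxaziridine, −78 to 0 °C
Reagents that add atoms: 2-(phenylsulfonyl)-3-phenyloxaziridine, O=S(=O)(N1OC1c1ccccc1)c1ccccc1
Why: Oxidative desulfonylation: hydroxylation of the sulfonyl-stabilised enolate gives an α-hydroxy sulfone that expels benzenesulfinate to the 1,2-dione, which enolises to the diosphenol.

Step 15
Reactants: 22 (E)-oct-2-en-4-one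
Product: 23 (2E,4R)-oct-2-en-4-ol
Conditions: (S)-2-methyl-CBS-oxazaborolidine (10 mol %), BH3·SMe2, THF, −30 °C; then H2O
Reagents that add atoms: none
Why: CBS reduction with the alkenyl group as the large substituent gives the (R)-allylic alcohol.

Step 16
Reactants: 21 diosphenol; 23 (2E,4R)-oct-2-en-4-ol
Product: 24 2-O-[(2E,4S)-oct-2-en-4-yl] enol ether
Conditions: PPh3, DIAD, toluene, 0 °C to rt
Reagents that add atoms: none
Why: Mitsunobu etherification of the acidic diosphenol proceeds with inversion to the (S)-configured allyl enol ether; of the two equilibrating enolate oxygens, the unhindered O2 (next to C3–H) should be alkylated in preference to O1 beside the fully substituted C8a (Curtin–Hammett control).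

Step 17
Reactants: 24 2-O-[(2E,4S)-oct-2-en-4-yl] enol ether
Product: 25 3-[(2R,3E)-oct-3-en-2-yl] diosphenol
Conditions: xylene, 150 °C (sealed tube), BHT (cat.)
Reagents that add atoms: none
Why: Claisen rearrangement through a chair transition state with the butyl group equatorial forms the C3–C1′ bond and transfers chirality from the (S)-ether carbon to (R)-C1′ with an (E)-alkene; the 1,2-dione then re-enolises towards the now fully substituted C3.

Step 18
Reactants: 25 3-[(2R,3E)-oct-3-en-2-yl] diosphenol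
Product: 26 3-[(2R)-octan-2-yl] diosphenol with free primary alcohol (TBS ether and methyl ketal retained)
Conditions: H2 (1 atm), Pd/C, EtOAc, rt
Reagents that add atoms: none
Why: Hydrogenation saturates the disubstituted side-chain alkene and cleaves the benzyl ether, while the tetrasubstituted conjugated enol double bond should not be reduced.

Step 19
Reactants: 26 3-[(2R)-octan-2-yl] diosphenol with free primary alcohol
Product: 27 (4R,4aS,5R,7S,8S,8aR)-2,5,8-trihydroxy-4-(3-hydroxypropanoyl)-4,7-dimethyl-3-[(2R)-octan-2-yl]-4a,5,6,7,8,8a-hexahydronaphthalen-1(4H)-one (target)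
Conditions: aq. HF (48 %), MeCN, 0 °C to rt
Reagents that add atoms: water, O
Why: Acidic fluoride removes the silyl ether and hydrolyses the mixed methyl ketal, releasing the C5 hydroxyl and the 3-hydroxypropanoyl ketone without touching any stereocentre.

**Compound list**
1 | allyl propanoate | CCC(=O)OCC=C | starting material
2 | 3-(benzyloxy)propanal | O=CCCOCc1ccccc1 | starting material
3 | allyl 5-(benzyloxy)-3-hydroxy-2-methylpentanoate (diastereomer mixture) | C=CCOC(=O)C(C)C(O)CCOCc1ccccc1 | intermediate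
4 | allyl 5-(benzyloxy)-2-methyl-3-oxopentanoate (racemic) | C=CCOC(=O)C(C)C(=O)CCOCc1ccccc1 | intermediate
5 | phenyl vinyl sulfone | C=CS(=O)(=O)c1ccccc1 | starting material
6 | allyl 2-[3-(benzyloxy)propanoyl]-2-methyl-4-(phenylsulfonyl)butanoate (racemic) | C=CCOC(=O)C(C)(CCS(=O)(=O)c1ccccc1)C(=O)CCOCc1ccccc1 | intermediate
7 | (4R)-1-(benzyloxy)-4-methyl-4-[2-(phenylsulfonyl)ethyl]hept-6-en-3-one | C=CC[C@@](CCS(=O)(=O)c1ccccc1)(C)C(=O)CCOCc1ccccc1 | intermediate
8 | (4R)-7-(benzyloxy)-4-methyl-4-[2-(phenylsulfonyl)ethyl]heptane-2,5-dione | CC(=O)C[C@@](CCS(=O)(=O)c1ccccc1)(C)C(=O)CCOCc1ccccc1 | intermediate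
9 | (E)-1-nitroprop-1-ene | C/C=C/[N+](=O)[O-] | starting material
10 | ethyl glyoxylate | CCOC(=O)C=O | starting material
11 | ethyl (E)-2-hydroxy-3-nitropent-3-enoate (racemic) | C/C=C(/[N+](=O)[O-])C(O)C(=O)OCC | intermediate
12 | ethyl (E)-2-acetoxy-3-nitropent-3-enoate (racemic) | C/C=C(/[N+](=O)[O-])C(OC(C)=O)C(=O)OCC | intermediate
13 | nitroacrylate: ethyl (4S,8R)-11-(benzyloxy)-4,8-dimethyl-3-nitro-6,9-dioxo-8-[2-(phenylsulfonyl)ethyl]undec-2-enoate (alkene geometry open) | CCOC(=O)C=C([N+](=O)[O-])[C@@H](C)CC(=O)C[C@@](CCS(=O)(=O)c1ccccc1)(C)C(=O)CCOCc1ccccc1 | intermediate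
14 | ring B nitro keto ester: ethyl 3-methyl-2-nitro-5-oxo-6-[6-(benzyloxy)-3-methyl-4-oxo-1-(phenylsulfonyl)hexan-3-yl]cyclohexane-1-carboxylate; ring locants 1, 2, 3, 5, 6 are target C8a, C8, C7, C5, C4a; all ring substituents equatorial; C4, C4a, C7, C8a as in the target | CCOC(=O)[C@H]1[C@H]([N+](=O)[O-])[C@@H](C)CC(=O)[C@@H]1[C@@](CCS(=O)(=O)c2ccccc2)(C)C(=O)CCOCc2ccccc2 | intermediate
15 | 5β-alcohol of 14 (equatorial OH at C5; open form of the hemiketal) | CCOC(=O)[C@H]1[C@H]([N+](=O)[O-])[C@@H](C)C[C@@H](O)[C@@H]1[C@@](CCS(=O)(=O)c2ccccc2)(C)C(=O)CCOCc2ccccc2 | intermediate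
16 | mixed methyl ketal: 2-methoxytetrahydrofuran O5–C(OMe)(CH2CH2OBn)–C4–C4a–C5 trans-fused to ring B, otherwise as 14 (ketal carbon unspecified, anomer mixture) | CCOC(=O)[C@H]1[C@H]([N+](=O)[O-])[C@@H](C)C[C@@H](O2)[C@@H]1[C@@](CCS(=O)(=O)c3ccccc3)(C)C2(OC)CCOCc3ccccc3 | intermediate
17 | β-keto ester: as 16 with a C8 ketone in place of CH–NO2 | CCOC(=O)[C@H]1C(=O)[C@@H](C)C[C@@H](O2)[C@@H]1[C@@](CCS(=O)(=O)c3ccccc3)(C)C2(OC)CCOCc3ccccc3 | intermediate
18 | β-hydroxy ester: as 17 with axial 8β-OH | CCOC(=O)[C@H]1[C@@H](O)[C@@H](C)C[C@@H](O2)[C@@H]1[C@@](CCS(=O)(=O)c3ccccc3)(C)C2(OC)CCOCc3ccccc3 | intermediate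
19 | 8β-O-TBS ether of 18 | CCOC(=O)[C@H]1[C@@H](O[Si](C)(C)C(C)(C)C)[C@@H](C)C[C@@H](O2)[C@@H]1[C@@](CCS(=O)(=O)c3ccccc3)(C)C2(OC)CCOCc3ccccc3 | intermediate
20 | tricyclic β-keto sulfone: trans-decalin (H-4a β, H-8a α) with C1 ketone, 2-phenylsulfonyl (epimers), 4α-methyl, 7β-methyl, 8β-OTBS and the 4β,5β-bridging 2-methoxytetrahydrofuran ketal | C1C(S(=O)(=O)c4ccccc4)C(=O)[C@H]2[C@@H](O[Si](C)(C)C(C)(C)C)[C@@H](C)C[C@@H](O3)[C@@H]2[C@@]1(C)C3(OC)CCOCc4ccccc4 | intermediate
21 | diosphenol: 2-hydroxy-2-en-1-one (C3–H) of the tricycle, sulfonyl group removed | C1=C(O)C(=O)[C@H]2[C@@H](O[Si](C)(C)C(C)(C)C)[C@@H](C)C[C@@H](O3)[C@@H]2[C@@]1(C)C3(OC)CCOCc4ccccc4 | intermediate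
22 | (E)-oct-2-en-4-one | C/C=C/C(=O)CCCC | starting material
23 | (2E,4R)-oct-2-en-4-ol | C/C=C/[C@H](O)CCCC | intermediate
24 | 2-O-[(2E,4S)-oct-2-en-4-yl] enol ether of 21 | C1=C(O[C@@H](CCCC)/C=C/C)C(=O)[C@H]2[C@@H](O[Si](C)(C)C(C)(C)C)[C@@H](C)C[C@@H](O3)[C@@H]2[C@@]1(C)C3(OC)CCOCc4ccccc4 | intermediate
25 | 3-[(2R,3E)-oct-3-en-2-yl] diosphenol | CCCC/C=C/[C@@H](C)C1=C(O)C(=O)[C@H]2[C@@H](O[Si](C)(C)C(C)(C)C)[C@@H](C)C[C@@H](O3)[C@@H]2[C@@]1(C)C3(OC)CCOCc4ccccc4 | intermediate
26 | 3-[(2R)-octan-2-yl] diosphenol with free primary alcohol, 8β-OTBS and methyl ketal retained | CCCCCC[C@@H](C)C1=C(O)C(=O)[C@H]2[C@@H](O[Si](C)(C)C(C)(C)C)[C@@H](C)C[C@@H](O3)[C@@H]2[C@@]1(C)C3(OC)CCO | intermediate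
27 | (4R,4aS,5R,7S,8S,8aR)-2,5,8-trihydroxy-4-(3-hydroxypropanoyl)-4,7-dimethyl-3-[(2R)-octan-2-yl]-4a,5,6,7,8,8a-hexahydronaphthalen-1(4H)-one | CCCCCC[C@@H](C)C1=C(O)C(=O)[C@H]2[C@@H](O)[C@@H](C)C[C@@H](O)[C@@H]2[C@@]1(C)C(=O)CCO | target

**Step count and risks**

Total step count: 19. Longest linear sequence: 16 steps (steps 1 to 5, 8 to 14 and 16 to 19).

Steps most likely to fail:

Step 8 (key annulation). The first conjugate addition may show poor facial selectivity, or the sequence may stall at 13, or lose nitrous acid, before the hindered C4a–C8a bond closes. The fallback sets out from 8 and returns at 14, making the two C–C bonds in separate operations. Ketone 8 is added to (E)-1-nitroprop-1-ene 9 under the same primary amine–thiourea catalysis (a standard ketone–nitroalkene Michael addition) to give γ-nitro ketone (2S,6R)-9-(benzyloxy)-2,6-dimethyl-1-nitro-6-[2-(phenylsulfonyl)ethyl]nonane-4,7-dione F1. Henry addition of its nitronate to ethyl glyoxylate 10 (Et3N, THF) gives nitro aldol ethyl 11-(benzyloxy)-2-hydroxy-4,8-dimethyl-3-nitro-6,9-dioxo-8-[2-(phenylsulfonyl)ethyl]undecanoate F2. Mesylation and elimination (MsCl, Et3N, −20 °C) give nitroacrylate 13, which is cyclised to 14 by intramolecular Michael addition (Et3N, toluene).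

Step 4 (decarboxylative allylation). Enantioface discrimination may be poor because decarboxylation delivers the acyclic, fully substituted enolate as a mixture of geometries. The fallback sets out from 6 and returns at 14. The allylation is run without asymmetric induction (Pd(PPh3)4, THF) to give racemic 1-(benzyloxy)-4-methyl-4-[2-(phenylsulfonyl)ethyl]hept-6-en-3-one F3. This is oxidised as in step 5 to racemic 7-(benzyloxy)-4-methyl-4-[2-(phenylsulfonyl)ethyl]heptane-2,5-dione F4. The catalyst-controlled annulation of step 8 then converts the two enantiomers into 14 and its C4 epimer F5, diastereomers to be separated by chromatography, so that C4 is resolved against the catalyst-set C7.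

Step 16 (Mitsunobu etherification). Alkylation may occur on the other enol oxygen (O1, after enolisation towards C8a), or with allylic transposition; either misplaces the side chain. The fallback sets out from 20 and returns at 25, building the enol ether regiospecifically. Reductive desulfonylation (SmI2, THF/MeOH, −78 °C) gives the tricyclic C1 ketone F6. Dehydrogenation through the kinetic C2 enolate (LiN(i-Pr)2, TMSCl; then Pd(OAc)2, MeCN, Saegusa oxidation) gives the 2-en-1-one F7. α-Iodination (I2, pyridine, CH2Cl2) gives the 2-iodo-2-en-1-one F8. Copper-catalysed C–O coupling of this vinyl iodide with (2E,4S)-oct-2-en-4-ol F9 (made from 22 as in step 15 with the enantiomeric oxazaborolidine; CuI, 3,4,7,8-tetramethyl-1,10-phenanthroline, Cs2CO3, toluene, 110 °C) forms enol ether 24 with retention at the carbinol carbon. Enol ether 24 then rearranges in the same pot to 25.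

Further compounds
F1 | step 8 | (2S,6R)-9-(benzyloxy)-2,6-dimethyl-1-nitro-6-[2-(phenylsulfonyl)ethyl]nonane-4,7-dione | [O-][N+](=O)C[C@@H](C)CC(=O)C[C@@](CCS(=O)(=O)c1ccccc1)(C)C(=O)CCOCc1ccccc1
F2 | step 8 | ethyl (4S,8R)-11-(benzyloxy)-2-hydroxy-4,8-dimethyl-3-nitro-6,9-dioxo-8-[2-(phenylsulfonyl)ethyl]undecanoate (mixture at C2 and C3) | CCOC(=O)C(O)C([N+](=O)[O-])[C@@H](C)CC(=O)C[C@@](CCS(=O)(=O)c1ccccc1)(C)C(=O)CCOCc1ccccc1
F3 | step 4 | racemic 1-(benzyloxy)-4-methyl-4-[2-(phenylsulfonyl)ethyl]hept-6-en-3-one | C=CCC(CCS(=O)(=O)c1ccccc1)(C)C(=O)CCOCc1ccccc1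
F4 | step 4 | racemic 7-(benzyloxy)-4-methyl-4-[2-(phenylsulfonyl)ethyl]heptane-2,5-dione | CC(=O)CC(CCS(=O)(=O)c1ccccc1)(C)C(=O)CCOCc1ccccc1
F5 | step 4 | C4 epimer of ring B nitro keto ester 14 | CCOC(=O)[C@H]1[C@H]([N+](=O)[O-])[C@@H](C)CC(=O)[C@@H]1[C@](CCS(=O)(=O)c2ccccc2)(C)C(=O)CCOCc2ccccc2
F6 | step 16 | tricyclic C1 ketone (20 without the sulfonyl group) | C1CC(=O)[C@H]2[C@@H](O[Si](C)(C)C(C)(C)C)[C@@H](C)C[C@@H](O3)[C@@H]2[C@@]1(C)C3(OC)CCOCc4ccccc4
F7 | step 16 | tricyclic 2-en-1-one | C1=CC(=O)[C@H]2[C@@H](O[Si](C)(C)C(C)(C)C)[C@@H](C)C[C@@H](O3)[C@@H]2[C@@]1(C)C3(OC)CCOCc4ccccc4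
F8 | step 16 | tricyclic 2-iodo-2-en-1-one | C1=C(I)C(=O)[C@H]2[C@@H](O[Si](C)(C)C(C)(C)C)[C@@H](C)C[C@@H](O3)[C@@H]2[C@@]1(C)C3(OC)CCOCc4ccccc4
F9 | step 16 | (2E,4S)-oct-2-en-4-ol | C/C=C/[C@@H](O)CCCC
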